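**Retrosynthetic overview**

- The target is quercetin (rings A, C and B intact) with a 4-hydroxybenzyl group on C8; the last disconnection is the hydrogenolytic removal of six O-benzyl groups.
- Key disconnection C8–CH2: both carbons are introduced as electrophiles, C8 as an aryl iodide and the benzylic carbon as the N-hydroxyphthalimide ester of an arylacetic acid, and are joined by a nickel-catalysed electroreductive decarboxylative coupling.
- Enabling features: C8 is the ring A carbon between ring oxygen O1 and the C7 oxygen and para to the C5 oxygen, the least hindered electron-rich CH of a 5,7-dialkoxychromen-4-one, so iodine can be placed there. The CH2 carbon is benzylic to the 4-oxygenated phenyl ring, so a carboxyl group on it is a traceless activator that leaves as CO2 and gives a stabilised radical.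
- The aryl iodide comes from quercetin by exhaustive O-benzylation and C8 iodination; the ester comes from 4-(benzyloxy)phenylacetic acid.
- Order of ring formation: no ring is built. The chromen-4-one (rings A and C) and catechol ring B come from quercetin, the fourth benzene ring from the arylacetic acid.

Key step: step 4

Remark on the chemistry: the target has no stereocentre, stereogenic axis or stereogenic double bond, so it is achiral and the route needs no stereocontrol.

**Route**

Step 1
Reactants: 1 quercetin; 2 benzyl bromide
Product: 3 3,3',4',5,7-penta-O-benzylquercetin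
Conditions: BnBr (7.5 equiv), K2CO3 (7.5 equiv), Bu4NI (cat.), DMF, Ar, rt then 75 °C
Reagents that add atoms: benzyl bromide (2), BrCc1ccccc1
Why: Williamson etherification of all five hydroxyl groups, with excess reagent and heat to force alkylation of the hydrogen-bonded 5-OH, under argon to protect the catechol from oxidation in base.

Step 2
Reactants: 3 3,3',4',5,7-penta-O-benzylquercetin; 4 N-iodosuccinimide
Product: 5 8-iodo-3,3',4',5,7-penta-O-benzylquercetin
Conditions: NIS (1.05 equiv), TFA (0.3 equiv), MeCN/CH2Cl2, 0 °C to rt, dark
Reagents that add atoms: N-iodosuccinimide (4), O=C1CCC(=O)N1I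
Why: Electrophilic aromatic iodination should go to C8, which is as activated as C6 (ortho to O7 and O1, para to O5) but far less hindered than C6 between two benzyloxy groups, while ring B is a less activated 1,2-dioxygenated ring conjugated to the electron-poor C2, in line with the known C8 halogenation of 5,7-dialkoxyflavones.

Step 3
Reactants: 6 4-(benzyloxy)phenylacetic acid; 7 N-hydroxyphthalimide
Product: 8 1,3-dioxoisoindolin-2-yl 2-[4-(benzyloxy)phenyl]acetate
Conditions: DIC (1.1 equiv), DMAP (5 mol %), CH2Cl2, 0 °C to rt
Reagents that add atoms: N-hydroxyphthalimide (7), O=C1c2ccccc2C(=O)N1O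
Why: Carbodiimide-mediated (Steglich-type) esterification turns the acid into a redox-active ester that is an electrophile at the benzylic carbon after one-electron reduction.

Step 4
Reactants: 5 8-iodo-3,3',4',5,7-penta-O-benzylquercetin; 8 1,3-dioxoisoindolin-2-yl 2-[4-(benzyloxy)phenyl]acetate
Product: 11 3,3',4',5,7-penta-O-benzyl-8-[4-(benzyloxy)benzyl]quercetin, via arylnickel(II) iodide 9 (not isolated), via 4-(benzyloxy)benzyl radical 10 (not isolated)
Conditions: NiBr2·glyme (10 mol %), dtbbpy (12 mol %), LiBr, DMA, undivided cell, Zn(+)/RVC(−), constant current, rt, Ar; 8 (1.8 equiv) added in portions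
Reagents that add atoms: none
Why: Cathodically generated Ni(0)(dtbbpy) inserts into the C8–I bond of 5 to give arylnickel(II) iodide 9, while single-electron reduction of the N-acyloxyphthalimide 8 cleaves its N–O bond and expels CO2 to leave the 4-(benzyloxy)benzyl radical 10. Capture of 10 by 9 gives an aryl(benzyl)nickel(III) species that reductively eliminates the C8–CH2 bond, and the cathode returns the nickel(I) left behind to nickel(0), the zinc anode supplying the two electrons. The closest known reaction type is the nickel-catalysed decarboxylative cross-electrophile coupling of N-hydroxyphthalimide esters with aryl iodides in its electroreductive form, in which arylacetic esters are established radical precursors. No ring is closed and no stereocentre is formed. The step needs cross-selectivity over bibenzyl formation, biaryl formation and hydrodeiodination, and it needs the chromen-4-one carbonyl and the benzyl ethers to stay untouched. The first should be secured by the two different activation modes of the partners (two-electron oxidative addition of the aryl iodide, one-electron fragmentation of the ester), by the current-limited, portionwise release of a stabilised benzylic radical and by the small size of the two ortho oxygens at C8 (O1 is tied back in the pyranone ring), the second by working at the potential of the nickel catalyst, which lies short of chromenone reduction.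

Step 5
Reactants: 11 3,3',4',5,7-penta-O-benzyl-8-[4-(benzyloxy)benzyl]quercetin
Product: 12 8-p-hydroxybenzylquercetin
Conditions: H2 (1 atm), 10% Pd/C, THF/MeOH, rt
Reagents that add atoms: none
Why: Catalytic hydrogenolysis should cleave all six aryl benzyl ethers while leaving the diarylmethane C–C bond and the tetrasubstituted C2=C3 bond of the vinylogous ester intact.

**Compound list**

1 | quercetin, 3,5,7-trihydroxy-2-(3,4-dihydroxyphenyl)-4H-chromen-4-one | O=c1c(O)c(-c2ccc(O)c(O)c2)oc2cc(O)cc(O)c12 | starting material
2 | benzyl bromide | BrCc1ccccc1 | starting material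
3 | 3,3',4',5,7-penta-O-benzylquercetin, 3,5,7-tris(benzyloxy)-2-[3,4-bis(benzyloxy)phenyl]-4H-chromen-4-one | O=c1c(OCc2ccccc2)c(-c2ccc(OCc3ccccc3)c(OCc3ccccc3)c2)oc2cc(OCc3ccccc3)cc(OCc3ccccc3)c12 | intermediate
4 | N-iodosuccinimide | O=C1CCC(=O)N1I | starting material
5 | 8-iodo-3,3',4',5,7-penta-O-benzylquercetin, iodine on the ring A carbon between O1 and the 7-benzyloxy group | O=c1c(OCc2ccccc2)c(-c2ccc(OCc3ccccc3)c(OCc3ccccc3)c2)oc2c(I)c(OCc3ccccc3)cc(OCc3ccccc3)c12 | intermediate
6 | 4-(benzyloxy)phenylacetic acid | OC(=O)Cc1ccc(OCc2ccccc2)cc1 | starting material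
7 | N-hydroxyphthalimide | O=C1c2ccccc2C(=O)N1O | starting material
8 | 1,3-dioxoisoindolin-2-yl 2-[4-(benzyloxy)phenyl]acetate (N-hydroxyphthalimide ester of 6) | O=C(Cc1ccc(OCc2ccccc2)cc1)ON1C(=O)c2ccccc2C1=O | intermediate
9 | arylnickel(II) iodide from oxidative addition at C8 of 5 (bipyridine ligand on nickel not drawn) | O=c1c(OCc2ccccc2)c(-c2ccc(OCc3ccccc3)c(OCc3ccccc3)c2)oc2c([Ni]I)c(OCc3ccccc3)cc(OCc3ccccc3)c12 | intermediate
10 | 4-(benzyloxy)benzyl radical | [CH2]c1ccc(OCc2ccccc2)cc1 | intermediate
11 | 3,3',4',5,7-penta-O-benzyl-8-[4-(benzyloxy)benzyl]quercetin, 3,5,7-tris(benzyloxy)-2-[3,4-bis(benzyloxy)phenyl]-8-[4-(benzyloxy)benzyl]-4H-chromen-4-one | O=c1c(OCc2ccccc2)c(-c2ccc(OCc3ccccc3)c(OCc3ccccc3)c2)oc2c(Cc3ccc(OCc4ccccc4)cc3)c(OCc3ccccc3)cc(OCc3ccccc3)c12 | intermediate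
12 | 8-p-hydroxybenzylquercetin, 3,5,7-trihydroxy-2-(3,4-dihydroxyphenyl)-8-(4-hydroxybenzyl)-4H-chromen-4-one (achiral) | O=c1c(O)c(-c2ccc(O)c(O)c2)oc2c(Cc3ccc(O)cc3)c(O)cc(O)c12 | target

**Step count**

Total steps: 5. Longest linear sequence: 4 (steps 1, 2, 4, 5 from quercetin); step 3 is a one-step branch.

**Steps most likely to fail**

Step 4. Capture of the benzylic radical at nickel may be slowed by the two ortho oxygens at C8, so that radical dimerisation and hydrodeiodination outrun the cross-coupling. The fallback replaces the radical cross-electrophile coupling by a two-electron cross-coupling with a preformed benzyl nucleophile. It sets out from 5. Commercial 4-(benzyloxy)benzyl chloride is converted with zinc dust and LiCl in THF into 4-(benzyloxy)benzylzinc chloride F1, which is joined to 5 in a palladium-catalysed Negishi coupling (Pd(OAc)2/SPhos, THF, rt to 50 °C). It comes back to the route at 11.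

Step 2. The iodination may lose site selectivity (attack at C6 or on ring B), or the acid may cleave the 5-O-benzyl group. The fallback places the iodine before ring C exists, so that its position is fixed by the ring closure. It sets out from benzyl bromide 2 and commercial 2,4,6-trihydroxyacetophenone and runs as follows:
- Bis-O-benzylation with 2 (K2CO3, DMF, rt) leaves the chelated hydroxyl free and gives 2-hydroxy-4,6-bis(benzyloxy)acetophenone F2.
- Iodination ortho to the free phenol (I2, HIO3, aqueous EtOH) gives 2-hydroxy-3-iodo-4,6-bis(benzyloxy)acetophenone F3.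
- Claisen–Schmidt condensation with commercial 3,4-bis(benzyloxy)benzaldehyde (KOH, EtOH) gives (E)-1-[2-hydroxy-3-iodo-4,6-bis(benzyloxy)phenyl]-3-[3,4-bis(benzyloxy)phenyl]prop-2-en-1-one F4.
- Algar–Flynn–Oyamada oxidative cyclisation (H2O2, NaOH, MeOH) through the only free phenol gives 3-hydroxy-8-iodo-5,7-bis(benzyloxy)-2-[3,4-bis(benzyloxy)phenyl]-4H-chromen-4-one F5, with the iodine next to the new ring oxygen.
- O-Benzylation of the 3-hydroxyl with 2 (K2CO3, DMF) brings the fallback back to the route at 5.

Step 5. Hydrogenolysis of six benzyl ethers may stall through catalyst poisoning by traces of iodide, zinc or nickel, or the C2=C3 bond may be partly saturated on prolonged exposure. The fallback replaces hydrogenolysis by Lewis acid cleavage. It sets out from 11, uses BCl3 with pentamethylbenzene as benzyl cation scavenger (CH2Cl2, −78 °C), and comes back to the route at 12; it makes no new compound.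

**Further compounds**

F1 | step 4 | 4-(benzyloxy)benzylzinc chloride | Cl[Zn]Cc1ccc(OCc2ccccc2)cc1
F2 | step 2 | 2-hydroxy-4,6-bis(benzyloxy)acetophenone | CC(=O)c1c(O)cc(OCc2ccccc2)cc1OCc1ccccc1
F3 | step 2 | 2-hydroxy-3-iodo-4,6-bis(benzyloxy)acetophenone | CC(=O)c1c(O)c(I)c(OCc2ccccc2)cc1OCc1ccccc1
F4 | step 2 | (E)-1-[2-hydroxy-3-iodo-4,6-bis(benzyloxy)phenyl]-3-[3,4-bis(benzyloxy)phenyl]prop-2-en-1-one | O=C(/C=C/c1ccc(OCc2ccccc2)c(OCc2ccccc2)c1)c1c(O)c(I)c(OCc2ccccc2)cc1OCc1ccccc1
F5 | step 2 | 3-hydroxy-8-iodo-5,7-bis(benzyloxy)-2-[3,4-bis(benzyloxy)phenyl]-4H-chromen-4-one | O=c1c(O)c(-c2ccc(OCc3ccccc3)c(OCc3ccccc3)c2)oc2c(I)c(OCc3ccccc3)cc(OCc3ccccc3)c12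
F0 | step 5 | none | none
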